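**Retrosynthetic overview**

1. The target is a 3,8''-biflavanone: unit 1 is a (2R,3S)-naringenin whose C3 is bonded to C8'' of unit 2, a (2''S)-4'''-O-methylnaringenin (unit 2 double-primed, its anisyl ring triple-primed).
2. The strategy rests on pyran ring C'', which is fused to ring A'' along C4a''–C8a'' with O1'' on C8a'', C4'' on C4a'' and the anisyl-bearing C2'' bonded to O1''. This is the atom pattern of a ring A'' ortho-quinone methide (O8a''=C8a''–C4a''=C4'') plus the C3''=C2'' bond of 4-vinylanisole.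
3. Disconnections: C4''=O from C4''–OMe; ring C'' by hetero-Diels–Alder (C4''–C3'' and O1''–C2'') from a ring A'' salicylaldehyde, HC(OMe)3 and 4-vinylanisole; the formyl group by ortho-formylation of the one free phenol (future O1''); ring C by annulation of a deoxybenzoin with 4-(benzyloxy)benzaldehyde (C2–C3, O1–C2); the deoxybenzoin by Hoesch acylation of phloroglucinol.
4. Ring order: rings A'', A, B and the anisyl ring are bought as arenes; ring C is closed in step 6, ring C'' in step 10. Unit 1 is resolved in step 9, and only acidic or neutral conditions follow.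
5. Protection: benzyl ethers on all phenols that stay masked (neutral hydrogenolysis at the end spares the 4'''-OMe), and one allyl ether that tags the single ring A'' oxygen destined to become O1''.

Key step: step 10

Assumption: the sense of induction of the chiral phosphoric acid on this substrate cannot be predicted; (R)-TRIP is written, and its antipode is used instead if that proves to be the catalyst matched with (2R,3S)-unit 1 for 2''S.

**Route**

Step 1
Reactants: 1 2,4,6-trihydroxybenzaldehyde; 2 benzyl bromide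
Product: 3 4,6-bis(benzyloxy)-2-hydroxybenzaldehyde
Conditions: BnBr (2.1 equiv), K2CO3, DMF, 0 °C to rt
Reagents that add atoms: benzyl bromide (BrCc1ccccc1)
Why: Williamson etherification in which the para hydroxyl and one of the two equivalent ortho hydroxyls react while the last ortho hydroxyl, hydrogen-bonded to the formyl oxygen, stays free (chelation-controlled alkylation of acylphloroglucinols).

Step 2
Reactants: 3 4,6-bis(benzyloxy)-2-hydroxybenzaldehyde; 4 allyl bromide
Product: 5 2-(allyloxy)-4,6-bis(benzyloxy)benzaldehyde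
Conditions: allyl bromide, K2CO3, DMF, 60 °C
Reagents that add atoms: allyl bromide (C=CCBr)
Why: More forcing Williamson etherification of the chelated phenol; the allyl ether marks the one ortho oxygen that will become O1'' and keeps it masked so that the later benzyl ketone cannot cyclodehydrate to a benzofuran.

Step 3
Reactants: 5 2-(allyloxy)-4,6-bis(benzyloxy)benzaldehyde; 6 tosylmethyl isocyanide (TosMIC)
Product: 8 2-[2-(allyloxy)-4,6-bis(benzyloxy)phenyl]acetonitrile, via N-formyl tosylenamine 7 (not isolated)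
Conditions: TosMIC, KOt-Bu, DME, −30 °C to rt; then MeOH, reflux
Reagents that add atoms: TosMIC ([C-]#[N+]CS(=O)(=O)c1ccc(C)cc1)
Why: Van Leusen reductive cyanation: the TosMIC anion adds to the aldehyde, the oxazoline opens to enamide 7, and methanolysis with loss of sulfinate gives the one-carbon-homologated nitrile, whose nitrile carbon becomes C4 of unit 1.

Step 4
Reactants: 8 2-[2-(allyloxy)-4,6-bis(benzyloxy)phenyl]acetonitrile; 9 phloroglucinol
Product: 11 2-[2-(allyloxy)-4,6-bis(benzyloxy)phenyl]-1-(2,4,6-trihydroxyphenyl)ethan-1-one, via ketiminium chloride 10 (not isolated)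
Conditions: ZnCl2, HCl (g), Et2O, 0 °C; then H2O, 90 °C
Reagents that add atoms: phloroglucinol (Oc1cc(O)cc(O)c1); water (O)
Why: Houben–Hoesch acylation: the HCl-activated nitrile is attacked once by the symmetric, highly nucleophilic phloroglucinol (the iminium product is deactivated towards a second acylation) and ketiminium salt 10 is hydrolysed to the aryl benzyl ketone, with no benzofuran formation because all three ring A'' oxygens are etherified.

Step 5
Reactants: 11 2-[2-(allyloxy)-4,6-bis(benzyloxy)phenyl]-1-(2,4,6-trihydroxyphenyl)ethan-1-one; 2 benzyl bromide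
Product: 12 2-[2-(allyloxy)-4,6-bis(benzyloxy)phenyl]-1-[2,4-bis(benzyloxy)-6-hydroxyphenyl]ethan-1-one
Conditions: BnBr (2.1 equiv), K2CO3, acetone, reflux
Reagents that add atoms: benzyl bromide (BrCc1ccccc1)
Why: Chelation-controlled Williamson etherification: two hydroxyls of the acylphloroglucinol are benzylated, the one hydrogen-bonded to the ketone stays free for ring closure, and K2CO3 is too weak to alkylate the benzylic methylene.

Step 6
Reactants: 12 2-[2-(allyloxy)-4,6-bis(benzyloxy)phenyl]-1-[2,4-bis(benzyloxy)-6-hydroxyphenyl]ethan-1-one; 13 4-(benzyloxy)benzaldehyde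
Product: 15 rac-trans-3-[2-(allyloxy)-4,6-bis(benzyloxy)phenyl]-5,7-bis(benzyloxy)-2-[4-(benzyloxy)phenyl]chroman-4-one, via alpha-aryl chalcone 14 (not isolated)
Conditions: piperidine, toluene, reflux, Dean–Stark
Reagents that add atoms: 4-(benzyloxy)benzaldehyde (O=Cc1ccc(OCc2ccccc2)cc1)
Why: Piperidine-mediated Knoevenagel condensation gives chalcone 14, whose free phenol closes ring C by oxa-Michael addition (the known annulation of 2-hydroxydeoxybenzoins with aryl aldehydes to 2,3-diarylchroman-4-ones); C3 is epimerisable under the conditions, so the 2,3-trans racemate should form as the thermodynamic product.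

Step 7
Reactants: 15 rac-trans-3-[2-(allyloxy)-4,6-bis(benzyloxy)phenyl]-5,7-bis(benzyloxy)-2-[4-(benzyloxy)phenyl]chroman-4-one
Product: 16 rac-trans-3-[2,4-bis(benzyloxy)-6-hydroxyphenyl]-5,7-bis(benzyloxy)-2-[4-(benzyloxy)phenyl]chroman-4-one
Conditions: Pd(PPh3)4 (5 mol%), morpholine, THF, rt
Reagents that add atoms: none
Why: Tsuji–Trost allyl transfer: zerovalent palladium ionises the aryl allyl ether to a pi-allyl complex that morpholine captures, releasing only the tagged phenol while the benzyl ethers and the ketone are untouched.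

Step 8
Reactants: 16 rac-trans-3-[2,4-bis(benzyloxy)-6-hydroxyphenyl]-5,7-bis(benzyloxy)-2-[4-(benzyloxy)phenyl]chroman-4-one; 17 paraformaldehyde (as formaldehyde)
Product: 19 rac-trans-3-[4,6-bis(benzyloxy)-3-formyl-2-hydroxyphenyl]-5,7-bis(benzyloxy)-2-[4-(benzyloxy)phenyl]chroman-4-one, via hydroxymethyl phenol 18 (not isolated)
Conditions: MgCl2, Et3N, (CH2O)n, MeCN, reflux
Reagents that add atoms: formaldehyde (C=O)
Why: Magnesium-phenoxide-directed ortho-formylation (Casnati–Skattebøl): the phenoxide delivers formaldehyde to its only free ortho carbon (the other is C8'') and benzylic alcohol 18 is oxidised in situ by hydride transfer to a second formaldehyde, so the formyl group lands on C4a'' beside the free O8a''–H and nowhere else; ketones with alpha hydrogens are tolerated by this method.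

Step 9
Reactants: 19 rac-trans-3-[4,6-bis(benzyloxy)-3-formyl-2-hydroxyphenyl]-5,7-bis(benzyloxy)-2-[4-(benzyloxy)phenyl]chroman-4-one
Product: 20 (2R,3S)-3-[4,6-bis(benzyloxy)-3-formyl-2-hydroxyphenyl]-5,7-bis(benzyloxy)-2-[4-(benzyloxy)phenyl]chroman-4-one
Conditions: preparative chiral HPLC, amylose tris(3,5-dimethylphenylcarbamate) phase, hexane/i-PrOH
Reagents that add atoms: none
Why: Chromatographic resolution on a chiral stationary phase, routine for flavanones; the (2R,3S) antipode (to be assigned by circular dichroism or anomalous-dispersion crystallography) is carried on, and the (2S,3R) antipode can be racemised with an amine base through reversible retro-oxa-Michael ring opening and recycled.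

Step 10
Reactants: 20 (2R,3S)-3-[4,6-bis(benzyloxy)-3-formyl-2-hydroxyphenyl]-5,7-bis(benzyloxy)-2-[4-(benzyloxy)phenyl]chroman-4-one; 21 4-vinylanisole; 22 trimethyl orthoformate
Product: 25 (2R,3S)-5,7-bis(benzyloxy)-2-[4-(benzyloxy)phenyl]-3-[(2S,4S)-5,7-bis(benzyloxy)-4-methoxy-2-(4-methoxyphenyl)chroman-8-yl]chroman-4-one, via dimethyl acetal 23 (not isolated), via ortho-quinone methide 24 (not isolated)
Conditions: (R)-TRIP (10 mol%), HC(OMe)3 (3 equiv), 4-vinylanisole (3 equiv), 4 Å MS, CH2Cl2, −20 °C to rt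
Reagents that add atoms: 4-vinylanisole (COc1ccc(C=C)cc1); trimethyl orthoformate (COC(OC)OC)
Why: Orthoformate and the acid turn the chelated aldehyde into acetal 23, which loses methanol to the 2-hydroxybenzyl oxocarbenium ion, the protonated form of 4-methoxy ortho-quinone methide 24, held by the chiral phosphate through ion pairing and hydrogen bonding. 4-Vinylanisole adds through its CH2 terminus to C4'' and the anisyl-stabilised positive charge building at C2'' is captured by O8a'', an asynchronous inverse-electron-demand oxa-[4+2] cycloaddition; the closest known reactions are the acid-promoted three-component chroman synthesis from salicylaldehydes, orthoformates and styrenes and the chiral phosphoric acid-catalysed cycloadditions of ortho-quinone methides with styrenes. Ring C'' is closed in this one [4+2] event as a six-membered ring from the heterodiene O8a''=C8a''–C4a''=C4'' and the alkene C3''=C2'' (C4''–C3'' leading, O1''–C2'' following). C4'' is set by the quinone methide face that the phosphate leaves open, reinforced or opposed by the unit 1 stereocentres next to C8'', and C2'' follows from the endo (2,4-cis) approach of the anisyl group; because unit 1 is already one enantiomer, any C2'' epimer is a diastereomer removable by chromatography. The step needs regioselectivity (O8a'' and not O5'' entering the pyran), secured because O5'' and O7'' are benzyl ethers and O8a''–H is the only free hydroxyl ortho to the formyl carbon, and chemoselectivity, secured because 4-vinylanisole is the only nucleophilic alkene present and the medium is acidic, where the base-labile C2 and C3 are safe.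

Step 11
Reactants: 25 (2R,3S)-5,7-bis(benzyloxy)-2-[4-(benzyloxy)phenyl]-3-[(2S,4S)-5,7-bis(benzyloxy)-4-methoxy-2-(4-methoxyphenyl)chroman-8-yl]chroman-4-one
Product: 27 (2R,3S)-5,7-bis(benzyloxy)-2-[4-(benzyloxy)phenyl]-3-[(2S)-5,7-bis(benzyloxy)-2-(4-methoxyphenyl)-4-oxochroman-8-yl]chroman-4-one, via hemiketal 26 (not isolated)
Conditions: DDQ (1.5 equiv), CH2Cl2/H2O (10:1), 0 °C to rt
Reagents that add atoms: water (O)
Why: DDQ abstracts hydride from C4''–H, the most hydridic position (benzylic to the trioxygenated ring A'' and alpha to OMe), water adds to the oxocarbenium ion and hemiketal 26 loses methanol to the aryl ketone (the known oxidative cleavage of electron-rich benzylic methyl ethers); the new carbonyl deactivates ring A'' against further oxidation and C2'' is not touched.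

Step 12
Reactants: 27 (2R,3S)-5,7-bis(benzyloxy)-2-[4-(benzyloxy)phenyl]-3-[(2S)-5,7-bis(benzyloxy)-2-(4-methoxyphenyl)-4-oxochroman-8-yl]chroman-4-one
Product: 28 (2R,3S)-5,7-dihydroxy-2-(4-hydroxyphenyl)-3-[(2S)-5,7-dihydroxy-2-(4-methoxyphenyl)-4-oxochroman-8-yl]chroman-4-one (CNP0140544.1)
Conditions: H2 (1 atm), Pd/C (10 wt%), EtOAc/MeOH, rt
Reagents that add atoms: none
Why: Heterogeneous hydrogenolysis of the five aryl benzyl ethers under neutral conditions; the aryl methyl ether, both aryl ketones and the three stereocentres (labile only to base) should survive, giving the target.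

**Compound list**

1 | 2,4,6-trihydroxybenzaldehyde | O=Cc1c(O)cc(O)cc1O | starting material
2 | benzyl bromide | BrCc1ccccc1 | starting material
3 | 4,6-bis(benzyloxy)-2-hydroxybenzaldehyde | O=Cc1c(O)cc(OCc2ccccc2)cc1OCc1ccccc1 | intermediate
4 | allyl bromide | C=CCBr | starting material
5 | 2-(allyloxy)-4,6-bis(benzyloxy)benzaldehyde | O=Cc1c(OCC=C)cc(OCc2ccccc2)cc1OCc1ccccc1 | intermediate
6 | tosylmethyl isocyanide (TosMIC) | [C-]#[N+]CS(=O)(=O)c1ccc(C)cc1 | starting material
7 | N-{2-[2-(allyloxy)-4,6-bis(benzyloxy)phenyl]-1-tosylethenyl}formamide (alkene geometry open) | O=CNC(=Cc1c(OCC=C)cc(OCc2ccccc2)cc1OCc1ccccc1)S(=O)(=O)c1ccc(C)cc1 | intermediate (not isolated)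
8 | 2-[2-(allyloxy)-4,6-bis(benzyloxy)phenyl]acetonitrile | N#CCc1c(OCC=C)cc(OCc2ccccc2)cc1OCc1ccccc1 | intermediate
9 | phloroglucinol | Oc1cc(O)cc(O)c1 | starting material
10 | ketiminium chloride of 11 | [NH2+]=C(Cc1c(OCC=C)cc(OCc2ccccc2)cc1OCc1ccccc1)c1c(O)cc(O)cc1O.[Cl-] | intermediate (not isolated)
11 | 2-[2-(allyloxy)-4,6-bis(benzyloxy)phenyl]-1-(2,4,6-trihydroxyphenyl)ethan-1-one | O=C(Cc1c(OCC=C)cc(OCc2ccccc2)cc1OCc1ccccc1)c1c(O)cc(O)cc1O | intermediate
12 | 2-[2-(allyloxy)-4,6-bis(benzyloxy)phenyl]-1-[2,4-bis(benzyloxy)-6-hydroxyphenyl]ethan-1-one | O=C(Cc1c(OCC=C)cc(OCc2ccccc2)cc1OCc1ccccc1)c1c(O)cc(OCc2ccccc2)cc1OCc1ccccc1 | intermediate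
13 | 4-(benzyloxy)benzaldehyde | O=Cc1ccc(OCc2ccccc2)cc1 | starting material
14 | alpha-aryl chalcone: 2-[2-(allyloxy)-4,6-bis(benzyloxy)phenyl]-1-[2,4-bis(benzyloxy)-6-hydroxyphenyl]-3-[4-(benzyloxy)phenyl]prop-2-en-1-one (alkene geometry open) | O=C(C(=Cc1ccc(OCc2ccccc2)cc1)c1c(OCC=C)cc(OCc2ccccc2)cc1OCc1ccccc1)c1c(O)cc(OCc2ccccc2)cc1OCc1ccccc1 | intermediate (not isolated)
15 | rac-trans-3-[2-(allyloxy)-4,6-bis(benzyloxy)phenyl]-5,7-bis(benzyloxy)-2-[4-(benzyloxy)phenyl]chroman-4-one (racemate; SMILES shows the 2R,3S enantiomer) | C=CCOc1cc(OCc2ccccc2)cc(OCc2ccccc2)c1[C@@H]1C(=O)c2c(OCc3ccccc3)cc(OCc3ccccc3)cc2O[C@H]1c1ccc(OCc2ccccc2)cc1 | intermediate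
16 | rac-trans-3-[2,4-bis(benzyloxy)-6-hydroxyphenyl]-5,7-bis(benzyloxy)-2-[4-(benzyloxy)phenyl]chroman-4-one (racemate; SMILES shows the 2R,3S enantiomer) | Oc1cc(OCc2ccccc2)cc(OCc2ccccc2)c1[C@@H]1C(=O)c2c(OCc3ccccc3)cc(OCc3ccccc3)cc2O[C@H]1c1ccc(OCc2ccccc2)cc1 | intermediate
17 | paraformaldehyde (formaldehyde source) | C=O | starting material
18 | rac-trans-3-[4,6-bis(benzyloxy)-2-hydroxy-3-(hydroxymethyl)phenyl]-5,7-bis(benzyloxy)-2-[4-(benzyloxy)phenyl]chroman-4-one (racemate; SMILES shows the 2R,3S enantiomer) | OCc1c(OCc2ccccc2)cc(OCc2ccccc2)c([C@@H]3C(=O)c4c(OCc5ccccc5)cc(OCc5ccccc5)cc4O[C@H]3c3ccc(OCc4ccccc4)cc3)c1O | intermediate (not isolated)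
19 | rac-trans-3-[4,6-bis(benzyloxy)-3-formyl-2-hydroxyphenyl]-5,7-bis(benzyloxy)-2-[4-(benzyloxy)phenyl]chroman-4-one (racemate; SMILES shows the 2R,3S enantiomer) | O=Cc1c(OCc2ccccc2)cc(OCc2ccccc2)c([C@@H]3C(=O)c4c(OCc5ccccc5)cc(OCc5ccccc5)cc4O[C@H]3c3ccc(OCc4ccccc4)cc3)c1O | intermediate
20 | (2R,3S)-3-[4,6-bis(benzyloxy)-3-formyl-2-hydroxyphenyl]-5,7-bis(benzyloxy)-2-[4-(benzyloxy)phenyl]chroman-4-one (key-step precursor) | O=Cc1c(OCc2ccccc2)cc(OCc2ccccc2)c([C@@H]3C(=O)c4c(OCc5ccccc5)cc(OCc5ccccc5)cc4O[C@H]3c3ccc(OCc4ccccc4)cc3)c1O | intermediate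
21 | 4-vinylanisole | COc1ccc(C=C)cc1 | starting material
22 | trimethyl orthoformate | COC(OC)OC | starting material
23 | dimethyl acetal of 20 | COC(OC)c1c(OCc2ccccc2)cc(OCc2ccccc2)c([C@@H]3C(=O)c4c(OCc5ccccc5)cc(OCc5ccccc5)cc4O[C@H]3c3ccc(OCc4ccccc4)cc3)c1O | intermediate (not isolated)
24 | 4-methoxy ortho-quinone methide of ring A'' (exocyclic geometry open) | COC=C1C(OCc2ccccc2)=CC(OCc2ccccc2)=C([C@@H]3C(=O)c4c(OCc5ccccc5)cc(OCc5ccccc5)cc4O[C@H]3c3ccc(OCc4ccccc4)cc3)C1=O | intermediate (not isolated)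
25 | (2R,3S)-5,7-bis(benzyloxy)-2-[4-(benzyloxy)phenyl]-3-[(2S,4S)-5,7-bis(benzyloxy)-4-methoxy-2-(4-methoxyphenyl)chroman-8-yl]chroman-4-one (2'',4''-cis) | COc1ccc([C@@H]2C[C@H](OC)c3c(OCc4ccccc4)cc(OCc4ccccc4)c([C@@H]4C(=O)c5c(OCc6ccccc6)cc(OCc6ccccc6)cc5O[C@H]4c4ccc(OCc5ccccc5)cc4)c3O2)cc1 | intermediate
26 | C4'' hemiketal (4''-hydroxy-4''-methoxy; C4'' configuration open) | COc1ccc([C@@H]2CC(O)(OC)c3c(OCc4ccccc4)cc(OCc4ccccc4)c([C@@H]4C(=O)c5c(OCc6ccccc6)cc(OCc6ccccc6)cc5O[C@H]4c4ccc(OCc5ccccc5)cc4)c3O2)cc1 | intermediate (not isolated)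
27 | (2R,3S)-5,7-bis(benzyloxy)-2-[4-(benzyloxy)phenyl]-3-[(2S)-5,7-bis(benzyloxy)-2-(4-methoxyphenyl)-4-oxochroman-8-yl]chroman-4-one | COc1ccc([C@@H]2CC(=O)c3c(OCc4ccccc4)cc(OCc4ccccc4)c([C@@H]4C(=O)c5c(OCc6ccccc6)cc(OCc6ccccc6)cc5O[C@H]4c4ccc(OCc5ccccc5)cc4)c3O2)cc1 | intermediate
28 | (2R,3S)-5,7-dihydroxy-2-(4-hydroxyphenyl)-3-[(2S)-5,7-dihydroxy-2-(4-methoxyphenyl)-4-oxochroman-8-yl]chroman-4-one (CNP0140544.1) | COc1ccc([C@@H]2CC(=O)c3c(O)cc(O)c([C@@H]4C(=O)c5c(O)cc(O)cc5O[C@H]4c4ccc(O)cc4)c3O2)cc1 | target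

**Step count and risks**

Total step count: 12. Longest linear sequence: 12 steps (1 to 28); phloroglucinol, 4-(benzyloxy)benzaldehyde, 4-vinylanisole and trimethyl orthoformate enter as commercial materials.

Most likely to fail, first: step 10. The acetal of the chelated, vinylogous-ester-like aldehyde may ionise too slowly under the weak chiral acid, so that acid-induced oligomerisation of 4-vinylanisole outruns its capture. Facial or endo/exo discrimination may also be incomplete, and the anisyl-substituted C2''–O1'' bond may re-ionise, eroding the diastereomer ratio. The fallback sets out from 20 and comes back to the route at 25. The formyl group of 20 is reduced chemoselectively (NaBH4, THF/EtOH, −40 °C; the hindered, doubly oxygen-conjugated C4 ketone should react far more slowly) to the (2R,3S)-salicyl alcohol F1. Dehydrative generation of the unsubstituted ortho-quinone methide from F1 with TRIP (using the enantiomer that sets 2''S on this substrate) in the presence of 21, the best-precedented mode of such cycloadditions, gives the C4''-unsubstituted (2''S)-flavan F2. Oxidative methoxylation of the activated C4'' methylene (DDQ, CH2Cl2/MeOH), known for 5,7-dialkoxyflavans, then gives 25 together with its C4'' epimer F3, and step 11 converts both into 27.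

Second: step 6. The Knoevenagel condensation may stall at the methylene shielded by the 2,6-dioxygenated ring A'', returning ketone or giving aldol/retro-aldol mixtures. The fallback sets out from 12 and comes back at 15. N,N-Dimethylformamide dimethyl acetal (toluene, 100 °C) closes 12 to the isoflavone F4, whose unsubstituted C2 takes up 4-(benzyloxy)phenylmagnesium bromide in a copper-catalysed conjugate addition (CuBr·SMe2, Me3SiCl, THF, −40 °C). Hydrolysis of the silyl enol ether and brief amine equilibration of C3 should give the trans racemate 15, the C2–aryl bond being made in place of the C2–C3 bond.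

Third: step 11. Hydride abstraction may compete at the anisyl-activated C2''–H (opening ring C''), or over-oxidation may dehydrogenate a flavanone ring. The fallback sets out from 25 and comes back at 27. The doubly oxygen-stabilised benzylic methyl ether is solvolysed (pyridinium p-toluenesulfonate, acetone/H2O, 40 °C) to the flavan-4''-ol F5 (either C4'' epimer), which Dess–Martin periodinane (NaHCO3, CH2Cl2) oxidises to 27 without any hydride-abstracting oxidant.

Further compounds
F1 | step 10 | (2R,3S)-3-[4,6-bis(benzyloxy)-2-hydroxy-3-(hydroxymethyl)phenyl]-5,7-bis(benzyloxy)-2-[4-(benzyloxy)phenyl]chroman-4-one (single enantiomer of 18) | OCc1c(OCc2ccccc2)cc(OCc2ccccc2)c([C@@H]3C(=O)c4c(OCc5ccccc5)cc(OCc5ccccc5)cc4O[C@H]3c3ccc(OCc4ccccc4)cc3)c1O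
F2 | step 10 | (2R,3S)-5,7-bis(benzyloxy)-2-[4-(benzyloxy)phenyl]-3-[(2S)-5,7-bis(benzyloxy)-2-(4-methoxyphenyl)chroman-8-yl]chroman-4-one | COc1ccc([C@@H]2CCc3c(OCc4ccccc4)cc(OCc4ccccc4)c([C@@H]4C(=O)c5c(OCc6ccccc6)cc(OCc6ccccc6)cc5O[C@H]4c4ccc(OCc5ccccc5)cc4)c3O2)cc1
F3 | step 10 | C4'' epimer of 25, (2''S,4''R), 2'',4''-trans | COc1ccc([C@@H]2C[C@@H](OC)c3c(OCc4ccccc4)cc(OCc4ccccc4)c([C@@H]4C(=O)c5c(OCc6ccccc6)cc(OCc6ccccc6)cc5O[C@H]4c4ccc(OCc5ccccc5)cc4)c3O2)cc1
F4 | step 6 | 3-[2-(allyloxy)-4,6-bis(benzyloxy)phenyl]-5,7-bis(benzyloxy)-4H-chromen-4-one | O=c1c(-c2c(OCC=C)cc(OCc3ccccc3)cc2OCc2ccccc2)coc2cc(OCc3ccccc3)cc(OCc3ccccc3)c12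
F5 | step 11 | (2R,3S)-5,7-bis(benzyloxy)-2-[4-(benzyloxy)phenyl]-3-[(2S)-5,7-bis(benzyloxy)-4-hydroxy-2-(4-methoxyphenyl)chroman-8-yl]chroman-4-one (C4'' configuration open) | COc1ccc([C@@H]2CC(O)c3c(OCc4ccccc4)cc(OCc4ccccc4)c([C@@H]4C(=O)c5c(OCc6ccccc6)cc(OCc6ccccc6)cc5O[C@H]4c4ccc(OCc5ccccc5)cc4)c3O2)cc1
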